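Remark on the chemistry: germacrane numbering is used throughout (ring C1–C10, lactone carbons C11–C13 on C7, C14 = methyl on C10, C15 = carbon on C4). The target SMILES is read as (6R,7S,8S,11S), with C1=C10 ring-cis (Z) and C4=C5 ring-trans (Z by priority rules, C15 cis to C6).

## Analysis of the target

The target is a germacranolide: a cyclodeca-1(10),4-diene (C1–C10) cis-fused at C6–C7 to an α-methyl-γ-butyrolactone (O6–C12(=O)–C11(C13H3)–C7). It carries a (2E)-4-hydroxy-2-methylbut-2-enoate on O8, a methyl group (C14) on C10 and a hydroxymethyl group (C15) on C4. The two trisubstituted ring alkenes have opposite ring geometry: C1=C10 is a neryl-type Z unit (C2 and C9 cis), whereas C4=C5 is ring-trans (C3 and C6 trans). The four stereocentres are contiguous. O6, the C11 branch on C7 and O8 lie on one face of the carbocycle (an all-cis triad), and H6, H7 and H11 lie on one face of the lactone, so that the C13 methyl sits on the concave face next to C8 (the kinetic C11 epimer). The feature that decides the strategy is the unit C6(O)–C7–C11–C12 inside the lactone: an oxygen-bearing carbon (C6, flanked by the C4=C5 unsaturation) bonded to C7, which carries a branched three-carbon unit whose end C12 is tied back to O6. This is the retron of a [2,3] shift of an O6–C12 ether, which means the ring bond C6–C7 and both of its stereocentres can come from a thirteen-membered cyclic ether. Sensitive points are the 1,5-diene (Cope rearrangement on heating, transannular cyclisation in acid), the epimerisable C11, two primary allylic alcohols and two acyl groups that can migrate or be cleaved by base. The difficulty is the ten-membered ring itself, the opposite geometry of its two alkenes, and the all-cis C6/C7/C8 triad next to a contra-thermodynamic C11.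

## Retrosynthetic reasoning

**31 back to 26 and 29.** The two silyl ethers of 30 are removed last. The C8–O ester bond of 30 is cut with inversion (Mitsunobu) to the alcohol 26 and the acid 29. The reason is the key step: there the C8 oxygen directs bond formation anti to itself, so it ends trans to the C7 branch, whereas the target has it cis. An inverting esterification lets the same centre serve first as control element and then be corrected while the acyl group is put on. Acid 29 comes from aldehyde 27 through ester 28.

**26 back to 21.** C11 is disconnected to the planar lactone enolate 24: kinetic protonation on the convex face gives 25 from either epimer of 23. The lactone carbonyl C12 of 23 is traced back through diol 22 to an isopropenyl group (C11=C12) on C7 and a free hydroxyl on C6 in 21. This turns the γ-lactone into a homoallylic alcohol.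

**21 back to 17.** The C4–C15 bond is cut (20 from vinyl iodide 19) and the C4=C5 alkene is returned to an alkyne (17). Hydroxyl-directed trans-hydroalumination of a propargylic alcohol delivers exactly what the target needs: hydrogen on C5 and the new substituent on C4 cis to C6, which is the ring-trans alkene. The alkyne removes one alkene geometry and C15 from the precursor, and it makes the C6 hydrogens the most acidic ones of the ether in the key step.

**17 back to 15 (key disconnection).** The ring bond C6–C7 is cut and O6 is joined to C12, which gives the thirteen-membered cyclic propargylic allylic ether 15. This bond is chosen because it joins two of the stereocentres and closes the carbocycle. The forward reaction has to deprotonate C6 and contract the ring from thirteen to ten members by a [2,3] shift, setting C6 and C7 and creating the isopropenyl group. The precursor 15 has one stereocentre (C8), no medium ring and no ring-trans alkene.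

**15 back to 10.** The O–C6 bond of 15 is cut to the bromo alcohol 14 (Williamson closure). Its Z-configured ene-1,4-diol unit (12, mono-silylated via 13) is traced back to the butenolide 11 and its alcohol 10. The five-membered lactone locks the Z geometry of C7=C11 and masks O8 and C12 at the same time.

**10 back to 7.** The C7=C11 bond is cut (Z-selective olefination) and the C8–O bond is cut (catalytic asymmetric α-oxygenation of an aldehyde by an amine catalyst). The only stereocentre of the precursor is thus set by the catalyst.

**7 back to 1.** The C7 aldehyde of 7 comes from cleavage of the terminal isopropylidene group of 4 via epoxide 6. The C2–C3 and C5–C6 bonds of 4 are made in one flask from bromide 2, a three-carbon propargyl dianion and a one-carbon electrophile. Nerol 1 supplies C2, C1, C10, C14, C9, C8 and C7 with the Z alkene already in place.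

## Alternatives that were turned down

Alternative 1: the textbook route, an intramolecular Nozaki–Hiyama-type allylation that forms C6–C7 from an open chain. The acyclic ω-formyl 2-(bromomethyl)enoate A1 would be cyclised with CrCl2 at high dilution. The allylchromium adds through C7 to the C6 aldehyde and the alkoxide closes the lactone to the α-methylene lactone A2, whose conjugate reduction would set C11. It was turned down for four reasons.
- The chair transition state of allylchromium additions favours the anti product, which is the trans-fused lactone, not the cis fusion needed here.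
- The relation of C7 to C8 would rest on the same poorly biased event.
- A1 must already contain both trisubstituted alkenes, including the isomerisable enal C4=C5 with C15, so the precursor is no simpler than the product in its alkene problems.
- The ring is closed end to end against the full entropic cost of a ten-membered ring.

Alternative 2: anionic oxy-Cope ring expansion (cut C8–C9, reconnect C1–C6). The 1,2-dialkenylcyclohexenol A3 (six-membered ring C1–C6, a 2-methoxyvinyl group on C6, an isopropenyl group on C1) would rearrange with KH and 18-crown-6 to the cyclodecadienone A4. It was turned down because the cyclohexene alkene C4=C5 is carried into the large ring as ring-cis and the chair transition state delivers C1=C10 as E, the exact opposite of the pairing in the target. Two alkene isomerisations would be needed, and the C7 side chain and all four stereocentres would still have to be introduced afterwards on the flexible ring (enolate alkylation at C7, ketone reduction at C6). The step count would exceed that of the chosen route.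

Alternative 3: ring-closing metathesis at C1=C10. The diene A5, which already holds the lactone and all four stereocentres, would be closed to A6 with the second-generation Grubbs catalyst. It was turned down because a trisubstituted alkene in a strained ten-membered ring is among the poorest metathesis cases (oligomers, no secured Z geometry). In addition the key step would build one bond and no stereocentre, so the whole stereotriad and C11 would have to be made by separate acyclic stereocontrol.

Key step: step 10

## Route

Step 1
Reactants: 1 nerol, (2Z)-3,7-dimethylocta-2,6-dien-1-ol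
Product: 2 neryl bromide, (2Z)-1-bromo-3,7-dimethylocta-2,6-diene
Conditions: PBr3 (0.4 equiv), Et2O, −10 °C
Reagents that add atoms: phosphorus tribromide, BrP(Br)Br
Why: SN2-type bromination of a primary allylic alcohol; at low temperature the Z alkene is kept and allylic transposition is avoided.

Step 2
Reactants: 2 neryl bromide
Product: 4 (6Z)-7,11-dimethyldodeca-6,10-dien-2-yn-1-ol, via lithium dienynyl acetylide 3 (not isolated)
Conditions: propyne, n-BuLi (2 equiv), TMEDA, Et2O–hexane, −78 → 0 °C; 2, −78 → 0 °C; then (CH2O)n, rt; H2O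
Reagents that add atoms: propyne, CC#C; formaldehyde (as paraformaldehyde), C=O
Why: propargylation of an allylic halide with 1,3-dilithiopropyne, which alkylates at its sp3 carbon (SN2, Z geometry retained); the lithium acetylide that remains is hydroxymethylated in the same flask.

Step 3
Reactants: 4 (6Z)-7,11-dimethyldodeca-6,10-dien-2-yn-1-ol
Product: 6 (6Z)-9-(3,3-dimethyloxiran-2-yl)-7-methylnon-6-en-2-yn-1-ol (racemic at the oxirane), via terminal bromohydrin 5 (not isolated)
Conditions: NBS, THF–H2O, 0 °C; then K2CO3, MeOH, rt
Reagents that add atoms: water, O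
Why: bromohydrin formation in aqueous medium is selective for the terminal isopropylidene alkene of polyprenyl chains (the internal trisubstituted alkene is shielded, the alkyne is inert); base closes the epoxide, whose stereocentre is destroyed in step 4.

Step 4
Reactants: 6 terminal epoxide
Product: 7 (4Z)-10-hydroxy-4-methyldec-4-en-8-ynal
Conditions: H5IO6, THF–Et2O, 0 °C
Reagents that add atoms: none
Why: periodic acid opens the epoxide to the glycol and cleaves it (glycol cleavage), releasing acetone and the C7 aldehyde with the C8 methylene next to it.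

Step 5
Reactants: 7 (4Z)-10-hydroxy-4-methyldec-4-en-8-ynal
Product: 10 (5R)-5-[(2Z)-8-hydroxy-2-methyloct-2-en-6-yn-1-yl]-3-methylfuran-2(5H)-one, via α-anilinooxy aldehyde 8 (not isolated), via Z-configured anilinooxy enoate 9 (not isolated)
Conditions: L-proline (20 mol %), PhNO, MeCN, −20 °C; then (CF3CH2O)2P(O)CH(CH3)CO2Et, KN(SiMe3)2, 18-crown-6, THF, −78 °C; then Zn, AcOH, THF, rt
Reagents that add atoms: nitrosobenzene, O=Nc1ccccc1; ethyl 2-[bis(2,2,2-trifluoroethoxy)phosphoryl]propanoate, CCOC(=O)C(C)P(=O)(OCC(F)(F)F)OCC(F)(F)F
Why: proline-catalysed α-aminoxylation (enamine attack on the oxygen of the nitroso group) sets C8 as R under catalyst control. Still–Gennari olefination gives the Z enoate (C8 cis to the ester), and zinc cleaves the N–O bond, after which the Z γ-hydroxy ester lactonises. Any E isomer cannot lactonise and is removed, so the butenolide secures the Z geometry of C7=C11.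

Step 6
Reactants: 10 butenolide alcohol
Product: 11 (5R)-5-[(2Z)-8-bromo-2-methyloct-2-en-6-yn-1-yl]-3-methylfuran-2(5H)-one
Conditions: CBr4, PPh3, CH2Cl2, 0 °C
Reagents that add atoms: carbon tetrabromide, BrC(Br)(Br)Br
Why: Appel bromination of the only hydroxyl group (primary, propargylic); the neutral conditions leave the butenolide and its acidic γ-hydrogen alone.

Step 7
Reactants: 11 butenolide bromide
Product: 12 (2Z,4R,6Z)-12-bromo-2,6-dimethyldodeca-2,6-dien-10-yne-1,4-diol
Conditions: i-Bu2AlH (3 equiv), CH2Cl2, −78 → −20 °C; aq. potassium sodium tartrate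
Reagents that add atoms: none
Why: 1,2-reduction of the butenolide through the lactol to the ene-1,4-diol, whose Z geometry is fixed by the ring it comes from; alkyl and propargylic bromides tolerate i-Bu2AlH at low temperature (as in the reduction of 4-bromocrotonates).

Step 8
Reactants: 12 bromo diol
Product: 14 (2Z,4R,6Z)-12-bromo-4-(tert-butyldimethylsilyloxy)-2,6-dimethyldodeca-2,6-dien-10-yn-1-ol, via bis-silyl ether 13 (not isolated)
Conditions: TBSOTf (2.4 equiv), 2,6-lutidine, CH2Cl2, −78 °C; then HF·pyridine, pyridine, THF, 0 °C
Reagents that add atoms: tert-butyldimethylsilyl triflate, CC(C)(C)[Si](C)(C)OS(=O)(=O)C(F)(F)F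
Why: exhaustive silylation followed by selective cleavage of the less hindered primary allylic silyl ether leaves the secondary C8 ether; a non-nucleophilic base is used because of the propargylic bromide.

Step 9
Reactants: 14 bromo alcohol
Product: 15 (3Z,5R,7Z)-5-(tert-butyldimethylsilyloxy)-3,7-dimethyl-1-oxacyclotrideca-3,7-dien-11-yne
Conditions: EtMgBr (1.05 equiv), THF, 0 °C; then HMPA, slow addition into THF at 60 °C (0.003 M)
Reagents that add atoms: none
Why: intramolecular Williamson etherification at high dilution. The primary propargylic bromide is a fast SN2 electrophile without β-hydrogens, the thirteen-membered ring with one alkyne and two cis alkenes is nearly strain-free, and the magnesium alkoxide is chosen to suppress a 1,4 silyl shift from O8 to O12.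

Step 10
Reactants: 15 thirteen-membered propargylic allylic ether
Product: 17 (6S,7R,8R)-8-(tert-butyldimethylsilyloxy)-15-norgermacra-1(10)Z,11-dien-4-yn-6-ol, via C6-lithiated ether 16 (not isolated)
Conditions: n-BuLi (1.5 equiv), THF–pentane, −78 → −40 °C; AcOH, −78 °C
Reagents that add atoms: none
Why: n-BuLi removes a proton from C6, the only carbon that is both propargylic and next to the ether oxygen, and carbanion 16 attacks C7 across the ring in a concerted suprafacial [2,3]-sigmatropic (Wittig) shift through a five-membered envelope transition state (C6, O, C12, C11, C7): the C6–C7 bond forms, the O–C12 bond breaks and C11=C12 becomes the isopropenyl double bond. The closest known reaction type is the [2,3]-Wittig ring contraction of thirteen-membered cyclic propargylic allylic ethers to cyclodecynols. The ten-membered carbocycle is closed transannularly by ring contraction (thirteen to ten; O, C12 and C11 leave the ring), not by an end-to-end cyclisation, so the entropic cost was already paid in the easy ether closure. C6 relative to C7: the Z geometry of C7=C11 (C8 cis to C12), with the slim alkynyl group exo in the envelope, gives the syn product, that is O6 and the isopropenyl group cis on the new ring; the methyl on C11 penalises the endo alternative. C7 relative to C8, and with it the absolute configuration: H8 eclipses the alkene to avoid allylic 1,3-strain with C12, the carbanion adds anti to the C8–O bond, and C9, which is tethered to C6 through the ring, lies on the attacked face, so the isopropenyl group ends trans to the silyloxy group and (8R) is translated into (6S,7R). The step needs site selectivity (C6 rather than the allylic C12, secured by the alkyne), a [2,3] rather than a [1,2] shift (secured by the low temperature) and face selectivity (secured by the C8 stereocentre and the ring tether); the cold acidic quench keeps the silyl group on O8.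

Step 11
Reactants: 17 cyclodecenynol
Product: 19 (6S,7R,8R)-8-(tert-butyldimethylsilyloxy)-4-iodo-15-norgermacra-1(10)Z,4Z,11-trien-6-ol, via sodium alkenylaluminate 18 (not isolated)
Conditions: NaAlH2(OCH2CH2OCH3)2 (2 equiv), THF, 0 °C → rt; then I2, THF, −78 °C
Reagents that add atoms: iodine, II
Why: hydroxyl-directed trans-hydroalumination of a propargylic alcohol. Hydride goes to C5 and aluminium to C4 within a five-membered oxa-aluminacycle, and iodinolysis with retention gives the iodoalkene with iodine cis to C6, which is the ring-trans C4=C5 alkene; the isopropenyl group and the silyl ether do not react.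

Step 12
Reactants: 19 vinyl iodide
Product: 20 (6R,7R,8R)-8-(tert-butyldimethylsilyloxy)germacra-1(10)Z,4Z,11(13)-triene-6,15-diol
Conditions: Bu3SnCH2OH, Pd2(dba)3 (5 mol %), AsPh3, CuI, NMP, 45 °C
Reagents that add atoms: (tributylstannyl)methanol, OC[Sn](CCCC)(CCCC)CCCC
Why: Stille hydroxymethylation with retention of the alkene geometry installs C15; the ligand and copper iodide allow a temperature low enough to keep the new 1,5-diene from Cope rearrangement.

Step 13
Reactants: 20 diol
Product: 21 (6R,7R,8R)-8-(tert-butyldimethylsilyloxy)-15-(tert-butyldiphenylsilyloxy)germacra-1(10)Z,4Z,11(13)-trien-6-ol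
Conditions: TBDPSCl, imidazole, CH2Cl2, 0 °C
Reagents that add atoms: tert-butyldiphenylsilyl chloride, CC(C)(C)[Si](Cl)(c1ccccc1)c1ccccc1
Why: the bulky silyl chloride takes the primary allylic hydroxyl and leaves the hindered secondary C6 hydroxyl free for the lactone.

Step 14
Reactants: 21 mono-silylated diol
Product: 22 (6R,7R,8R)-8-(tert-butyldimethylsilyloxy)-15-(tert-butyldiphenylsilyloxy)germacra-1(10)Z,4Z-diene-6,12-diol (both C11 epimers)
Conditions: 9-BBN (3 equiv), THF, 0 °C → rt; then NaOH, H2O2, 0 °C
Reagents that add atoms: hydrogen peroxide, OO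
Why: 9-BBN hydroborates the 1,1-disubstituted isopropenyl alkene far faster than the two trisubstituted ring alkenes and places oxygen on C12. C11 is formed here without reliable control, so both epimers are carried on and C11 is fixed in step 16.

Step 15
Reactants: 22 1,4-diol
Product: 23 (6R,7R,8R)-8-(tert-butyldimethylsilyloxy)-15-(tert-butyldiphenylsilyloxy)germacra-1(10)Z,4Z-dien-12,6-olide (both C11 epimers)
Conditions: TEMPO (20 mol %), PhI(OAc)2 (2.5 equiv), CH2Cl2, rt
Reagents that add atoms: none
Why: the oxoammonium oxidation takes the primary alcohol to the aldehyde, the cis-disposed C6 hydroxyl closes the lactol, and a second oxidation gives the γ-lactone; the cis ring fusion follows from the cis relation set in step 10.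

Step 16
Reactants: 23 lactone (C11 epimers)
Product: 25 (6R,7R,8R,11S)-8-(tert-butyldimethylsilyloxy)-15-(tert-butyldiphenylsilyloxy)germacra-1(10)Z,4Z-dien-12,6-olide, via lithium lactone enolate 24 (not isolated)
Conditions: LiN(i-Pr)2 (1.2 equiv), THF, −78 °C; then AcOH, THF, −78 °C
Reagents that add atoms: none
Why: a stereoconvergent step, since both C11 epimers give the same planar enolate. Kinetic C-protonation occurs on the convex face, trans to C8 on the neighbouring C7 (the face of H6 and H7), which puts H11 cis to H7 and the methyl cis to C8 (11S). The enolate is kept at −78 °C so that the allylic C6–O bond does not enter an ester-enolate Claisen rearrangement.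

Step 17
Reactants: 25 bis-silyl lactone
Product: 26 (6R,7S,8R,11S)-15-(tert-butyldiphenylsilyloxy)-8-hydroxygermacra-1(10)Z,4Z-dien-12,6-olide
Conditions: HF·pyridine, pyridine, THF, 0 °C → rt
Reagents that add atoms: none
Why: buffered acidic fluoride cleaves the secondary tert-butyldimethylsilyl ether much faster than the primary tert-butyldiphenylsilyl ether and is mild enough for the 1,5-diene and the lactone.

Step 18
Reactants: 27 (tert-butyldimethylsilyloxy)acetaldehyde
Product: 28 ethyl (2E)-4-(tert-butyldimethylsilyloxy)-2-methylbut-2-enoate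
Conditions: Ph3P=C(CH3)CO2Et, CH2Cl2, rt
Reagents that add atoms: ethyl 2-(triphenylphosphoranylidene)propanoate, CCOC(=O)C(C)=P(c1ccccc1)(c1ccccc1)c1ccccc1
Why: Wittig reaction of a stabilised ylide, E-selective for the trisubstituted enoate.

Step 19
Reactants: 28 ethyl ester
Product: 29 (2E)-4-(tert-butyldimethylsilyloxy)-2-methylbut-2-enoic acid
Conditions: LiOH, THF–MeOH–H2O, rt; then 1 M HCl to pH 4, 0 °C
Reagents that add atoms: lithium hydroxide, [Li+].[OH-]
Why: saponification; the primary silyl ether survives aqueous base and the brief cold acidification.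

Step 20
Reactants: 26 C8 alcohol; 29 protected acid
Product: 30 (6R,7S,8S,11S)-15-(tert-butyldiphenylsilyloxy)-8-[(2E)-4-(tert-butyldimethylsilyloxy)-2-methylbut-2-enoyloxy]germacra-1(10)Z,4Z-dien-12,6-olide
Conditions: PPh3, DIAD, toluene, 0 °C → rt
Reagents that add atoms: none
Why: Mitsunobu esterification: the carboxylate displaces the activated C8 oxygen by SN2 with inversion, which turns the (8R) control element into the (8S) ester cis to the lactone branch; C8 is not allylic, so no SN2′ path exists.

Step 21
Reactants: 30 bis-silyl ether of the target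
Product: 31 target, (6R,7S,8S,11S)-15-hydroxy-8-[(2E)-4-hydroxy-2-methylbut-2-enoyloxy]germacra-1(10)Z,4Z-dien-12,6-olide
Conditions: Bu4NF, AcOH (1:1), THF, 0 °C → rt
Reagents that add atoms: none
Why: buffered fluoride removes both primary silyl ethers; the acetic acid buffer prevents acyl migration, ester cleavage and epimerisation at C11.

## Compound list

1 | nerol, (2Z)-3,7-dimethylocta-2,6-dien-1-ol | OC/C=C(/C)CCC=C(C)C | starting material
2 | neryl bromide, (2Z)-1-bromo-3,7-dimethylocta-2,6-diene | BrC/C=C(/C)CCC=C(C)C | intermediate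
3 | lithium (5Z)-6,10-dimethylundeca-5,9-dien-1-yn-1-ide | [Li]C#CCC/C=C(/C)CCC=C(C)C | intermediate
4 | (6Z)-7,11-dimethyldodeca-6,10-dien-2-yn-1-ol | OCC#CCC/C=C(/C)CCC=C(C)C | intermediate
5 | (6Z)-10-bromo-7,11-dimethyldodec-6-en-2-yne-1,11-diol (racemic) | OCC#CCC/C=C(/C)CCC(Br)C(C)(C)O | intermediate
6 | (6Z)-9-(3,3-dimethyloxiran-2-yl)-7-methylnon-6-en-2-yn-1-ol (racemic) | OCC#CCC/C=C(/C)CCC1OC1(C)C | intermediate
7 | (4Z)-10-hydroxy-4-methyldec-4-en-8-ynal | OCC#CCC/C=C(/C)CCC=O | intermediate
8 | (2R,4Z)-10-hydroxy-4-methyl-2-[(phenylamino)oxy]dec-4-en-8-ynal | OCC#CCC/C=C(/C)C[C@@H](ONc1ccccc1)C=O | intermediate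
9 | ethyl (2Z,4R,6Z)-12-hydroxy-2,6-dimethyl-4-[(phenylamino)oxy]dodeca-2,6-dien-10-ynoate | OCC#CCC/C=C(/C)C[C@@H](ONc1ccccc1)/C=C(/C)C(=O)OCC | intermediate
10 | (5R)-5-[(2Z)-8-hydroxy-2-methyloct-2-en-6-yn-1-yl]-3-methylfuran-2(5H)-one | OCC#CCC/C=C(/C)C[C@H]1OC(=O)C(C)=C1 | intermediate
11 | (5R)-5-[(2Z)-8-bromo-2-methyloct-2-en-6-yn-1-yl]-3-methylfuran-2(5H)-one | BrCC#CCC/C=C(/C)C[C@H]1OC(=O)C(C)=C1 | intermediate
12 | (2Z,4R,6Z)-12-bromo-2,6-dimethyldodeca-2,6-dien-10-yne-1,4-diol | BrCC#CCC/C=C(/C)C[C@@H](O)/C=C(/C)CO | intermediate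
13 | (2Z,4R,6Z)-12-bromo-1,4-bis(tert-butyldimethylsilyloxy)-2,6-dimethyldodeca-2,6-dien-10-yne | BrCC#CCC/C=C(/C)C[C@@H](O[Si](C)(C)C(C)(C)C)/C=C(/C)CO[Si](C)(C)C(C)(C)C | intermediate
14 | (2Z,4R,6Z)-12-bromo-4-(tert-butyldimethylsilyloxy)-2,6-dimethyldodeca-2,6-dien-10-yn-1-ol | BrCC#CCC/C=C(/C)C[C@@H](O[Si](C)(C)C(C)(C)C)/C=C(/C)CO | intermediate
15 | (3Z,5R,7Z)-5-(tert-butyldimethylsilyloxy)-3,7-dimethyl-1-oxacyclotrideca-3,7-dien-11-yne | C1C#CCC/C=C(/C)C[C@@H](O[Si](C)(C)C(C)(C)C)/C=C(/C)CO1 | intermediate
16 | 13-lithio derivative of 15 (lithium on the propargylic OCH carbon, C6) | [Li]C1C#CCC/C=C(/C)C[C@@H](O[Si](C)(C)C(C)(C)C)/C=C(/C)CO1 | intermediate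
17 | (6S,7R,8R)-8-(tert-butyldimethylsilyloxy)-15-norgermacra-1(10)Z,11-dien-4-yn-6-ol; (1S,6Z,9R,10R)-9-(tert-butyldimethylsilyloxy)-7-methyl-10-(prop-1-en-2-yl)cyclodec-6-en-2-yn-1-ol | C/C1=C/CCC#C[C@@H](O)[C@@H](C(C)=C)[C@H](O[Si](C)(C)C(C)(C)C)C1 | intermediate
18 | sodium alkenylaluminate of 17 (five-membered ring O6–Al–C4=C5–C6, two 2-methoxyethoxy groups on aluminium) | C/C1=C/CC/C2=C/[C@@H](O[Al-]2(OCCOC)OCCOC)[C@@H](C(C)=C)[C@H](O[Si](C)(C)C(C)(C)C)C1.[Na+] | intermediate
19 | (6S,7R,8R)-8-(tert-butyldimethylsilyloxy)-4-iodo-15-norgermacra-1(10)Z,4Z,11-trien-6-ol | C/C1=C/CC/C(I)=C/[C@@H](O)[C@@H](C(C)=C)[C@H](O[Si](C)(C)C(C)(C)C)C1 | intermediate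
20 | (6R,7R,8R)-8-(tert-butyldimethylsilyloxy)germacra-1(10)Z,4Z,11(13)-triene-6,15-diol | C/C1=C/CC/C(CO)=C/[C@@H](O)[C@@H](C(C)=C)[C@H](O[Si](C)(C)C(C)(C)C)C1 | intermediate
21 | (6R,7R,8R)-8-(tert-butyldimethylsilyloxy)-15-(tert-butyldiphenylsilyloxy)germacra-1(10)Z,4Z,11(13)-trien-6-ol | C/C1=C/CC/C(CO[Si](c2ccccc2)(c2ccccc2)C(C)(C)C)=C/[C@@H](O)[C@@H](C(C)=C)[C@H](O[Si](C)(C)C(C)(C)C)C1 | intermediate
22 | (6R,7R,8R)-8-(tert-butyldimethylsilyloxy)-15-(tert-butyldiphenylsilyloxy)germacra-1(10)Z,4Z-diene-6,12-diol, both C11 epimers | C/C1=C/CC/C(CO[Si](c2ccccc2)(c2ccccc2)C(C)(C)C)=C/[C@@H](O)[C@@H](C(C)CO)[C@H](O[Si](C)(C)C(C)(C)C)C1 | intermediate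
23 | (6R,7R,8R)-8-(tert-butyldimethylsilyloxy)-15-(tert-butyldiphenylsilyloxy)germacra-1(10)Z,4Z-dien-12,6-olide, both C11 epimers | C/C1=C/CC/C(CO[Si](c3ccccc3)(c3ccccc3)C(C)(C)C)=C/[C@H]2OC(=O)C(C)[C@H]2[C@H](O[Si](C)(C)C(C)(C)C)C1 | intermediate
24 | lithium enolate of 23 (C11=C12, O–Li) | C/C1=C/CC/C(CO[Si](c3ccccc3)(c3ccccc3)C(C)(C)C)=C/[C@H]2OC(O[Li])=C(C)[C@H]2[C@H](O[Si](C)(C)C(C)(C)C)C1 | intermediate
25 | (6R,7R,8R,11S)-8-(tert-butyldimethylsilyloxy)-15-(tert-butyldiphenylsilyloxy)germacra-1(10)Z,4Z-dien-12,6-olide | C/C1=C/CC/C(CO[Si](c3ccccc3)(c3ccccc3)C(C)(C)C)=C/[C@H]2OC(=O)[C@@H](C)[C@H]2[C@H](O[Si](C)(C)C(C)(C)C)C1 | intermediate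
26 | (6R,7S,8R,11S)-15-(tert-butyldiphenylsilyloxy)-8-hydroxygermacra-1(10)Z,4Z-dien-12,6-olide | C/C1=C/CC/C(CO[Si](c3ccccc3)(c3ccccc3)C(C)(C)C)=C/[C@H]2OC(=O)[C@@H](C)[C@H]2[C@H](O)C1 | intermediate
27 | (tert-butyldimethylsilyloxy)acetaldehyde | O=CCO[Si](C)(C)C(C)(C)C | starting material
28 | ethyl (2E)-4-(tert-butyldimethylsilyloxy)-2-methylbut-2-enoate | CCOC(=O)/C(C)=C/CO[Si](C)(C)C(C)(C)C | intermediate
29 | (2E)-4-(tert-butyldimethylsilyloxy)-2-methylbut-2-enoic acid | OC(=O)/C(C)=C/CO[Si](C)(C)C(C)(C)C | intermediate
30 | (6R,7S,8S,11S)-15-(tert-butyldiphenylsilyloxy)-8-[(2E)-4-(tert-butyldimethylsilyloxy)-2-methylbut-2-enoyloxy]germacra-1(10)Z,4Z-dien-12,6-olide | C/C1=C/CC/C(CO[Si](c3ccccc3)(c3ccccc3)C(C)(C)C)=C/[C@H]2OC(=O)[C@@H](C)[C@H]2[C@@H](OC(=O)/C(C)=C/CO[Si](C)(C)C(C)(C)C)C1 | intermediate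
31 | (6R,7S,8S,11S)-15-hydroxy-8-[(2E)-4-hydroxy-2-methylbut-2-enoyloxy]germacra-1(10)Z,4Z-dien-12,6-olide (CNP0222998.3) | C/C1=C/CC/C(CO)=C/[C@H]2OC(=O)[C@@H](C)[C@H]2[C@@H](OC(=O)/C(C)=C/CO)C1 | target

## Step count and risk

Total step count: 21. Longest linear sequence: 19 (steps 1–17, 20 and 21); steps 18 and 19 make the side-chain acid.

Least certain steps, the key step first:

**Step 10 (key step).** Three processes can interfere.
- Insufficient face discrimination by the C8 silyloxy group would give the C6/C7 bis-epimer.
- A [1,2] shift or deprotonation at the allylic C12 could compete with the [2,3] path.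
- A 1,3 silyl transfer from O8 to the new O6 alkoxide could occur on warming.

Fallback: close the ring by a chromium-mediated allylation instead of the ring contraction, setting out from 14. The propargylic bromide is oxidised with N-methylmorpholine N-oxide to the ynal (6Z,9R,10Z)-9-(tert-butyldimethylsilyloxy)-12-hydroxy-7,11-dimethyldodeca-6,10-dien-2-ynal F1. The allylic alcohol is converted through its mesylate with LiBr into the allylic bromide F2. CrCl2 in THF at high dilution then forms the allylchromium, which adds through C7 to the C6 aldehyde with allylic transposition and gives the same connectivity as 17. The chair transition state of such additions should favour the anti product, the C6 epimer of 17, (6R,7R,8R)-8-(tert-butyldimethylsilyloxy)-15-norgermacra-1(10)Z,11-dien-4-yn-6-ol F3. F3 is inverted at the propargylic carbinol by a Mitsunobu reaction with 4-nitrobenzoic acid to the 4-nitrobenzoate F4, and methanolysis (K2CO3, MeOH) returns to the route at 17.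

**Step 5.** The α-anilinooxy aldehyde may lose configurational integrity under the basic olefination, and the Z/E ratio may be poor. Fallback from 7: the same aminoxylation, but trapping with the neutral stabilised ylide Ph3P=C(CH3)CO2Et and N–O cleavage with zinc gives the E ester ethyl (2E,4R,6Z)-4,12-dihydroxy-2,6-dimethyldodeca-2,6-dien-10-ynoate F5. Ultraviolet irradiation then equilibrates the enoate geometry, and the Z isomer is drained by lactonisation, which returns to the route at 10.

**Step 12.** The hindered trisubstituted iodide may transmetalate slowly, so that protodestannylation of the reagent or, on heating, Cope rearrangement of the 1,5-diene takes over. Fallback from 19: carbonylative lactonisation (Pd(PPh3)4, CO, Et3N, 40 °C), in which the C6 hydroxyl traps the acylpalladium, gives the 15,6-butenolide F6. Reduction with i-Bu2AlH returns to the route at diol 20.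

**Step 16.** Protonation of the enolate may show poor facial selectivity, or the enolate may rearrange if it warms. Fallback from 23: the enolate is brominated (LiN(i-Pr)2, then BrCl2CCCl2Br) on the convex face to the 11-bromo lactone F7. Anti elimination with DBU can only use the methyl hydrogens, because H7 is syn to bromine, and gives the 11(13)-methylene lactone F8. Hydrogenation with RhCl(PPh3)3 adds hydrogen to the exocyclic alkene from the convex face and returns to the route at 25.

**Step 20.** At the hindered C8 the Mitsunobu reaction may stall or divert to elimination towards C9 (a diene conjugated with C1=C10). Fallback from 26: Dess–Martin oxidation gives the 8-oxo lactone F9. Reduction with NaBH4 and CeCl3 at −78 °C, with hydride entering on the face away from the lactone, should give the all-cis (8S) alcohol F10. Esterification of F10 with 29 under Yamaguchi conditions (2,4,6-trichlorobenzoyl chloride, Et3N, then DMAP) proceeds with retention and returns to the route at 30.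

## Further compounds

F1 | step 10 | (6Z,9R,10Z)-9-(tert-butyldimethylsilyloxy)-12-hydroxy-7,11-dimethyldodeca-6,10-dien-2-ynal | O=CC#CCC/C=C(/C)C[C@@H](O[Si](C)(C)C(C)(C)C)/C=C(/C)CO
F2 | step 10 | (6Z,9R,10Z)-12-bromo-9-(tert-butyldimethylsilyloxy)-7,11-dimethyldodeca-6,10-dien-2-ynal | O=CC#CCC/C=C(/C)C[C@@H](O[Si](C)(C)C(C)(C)C)/C=C(/C)CBr
F3 | step 10 | (6R,7R,8R)-8-(tert-butyldimethylsilyloxy)-15-norgermacra-1(10)Z,11-dien-4-yn-6-ol (C6 epimer of 17) | C/C1=C/CCC#C[C@H](O)[C@@H](C(C)=C)[C@H](O[Si](C)(C)C(C)(C)C)C1
F4 | step 10 | 4-nitrobenzoate of 17 | C/C1=C/CCC#C[C@@H](OC(=O)c2ccc(cc2)[N+](=O)[O-])[C@@H](C(C)=C)[C@H](O[Si](C)(C)C(C)(C)C)C1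
F5 | step 5 | ethyl (2E,4R,6Z)-4,12-dihydroxy-2,6-dimethyldodeca-2,6-dien-10-ynoate | OCC#CCC/C=C(/C)C[C@@H](O)/C=C(\C)C(=O)OCC
F6 | step 12 | 15,6-butenolide of the cyclodecadiene (lactone O6–C15(=O) on C4=C5, isopropenyl on C7, silyl ether on C8) | C/C1=C/CC/C2=C/[C@@H](OC2=O)[C@@H](C(C)=C)[C@H](O[Si](C)(C)C(C)(C)C)C1
F7 | step 16 | 11-bromo derivative of 23 (bromine on the convex face) | C/C1=C/CC/C(CO[Si](c3ccccc3)(c3ccccc3)C(C)(C)C)=C/[C@H]2OC(=O)[C@@](Br)(C)[C@H]2[C@H](O[Si](C)(C)C(C)(C)C)C1
F8 | step 16 | 8-(tert-butyldimethylsilyloxy)-15-(tert-butyldiphenylsilyloxy)germacra-1(10)Z,4Z,11(13)-trien-12,6-olide | C/C1=C/CC/C(CO[Si](c3ccccc3)(c3ccccc3)C(C)(C)C)=C/[C@H]2OC(=O)C(=C)[C@H]2[C@H](O[Si](C)(C)C(C)(C)C)C1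
F9 | step 20 | 15-(tert-butyldiphenylsilyloxy)-8-oxogermacra-1(10)Z,4Z-dien-12,6-olide | C/C1=C/CC/C(CO[Si](c3ccccc3)(c3ccccc3)C(C)(C)C)=C/[C@H]2OC(=O)[C@@H](C)[C@H]2C(=O)C1
F10 | step 20 | (8S)-15-(tert-butyldiphenylsilyloxy)-8-hydroxygermacra-1(10)Z,4Z-dien-12,6-olide (C8 epimer of 26) | C/C1=C/CC/C(CO[Si](c3ccccc3)(c3ccccc3)C(C)(C)C)=C/[C@H]2OC(=O)[C@@H](C)[C@H]2[C@@H](O)C1
A1 | alternative 1 | acyclic ω-formyl 2-(bromomethyl)enoate (C6 aldehyde, C13 bromide, C12 methyl ester, silyl ethers on O8 and O15) | O=C/C=C(CO[Si](C)(C)C(C)(C)C)/CC/C=C(/C)C[C@H](O[Si](C)(C)C(C)(C)C)/C=C(\CBr)C(=O)OC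
A2 | alternative 1 | cis-fused 11(13)-methylene lactone, bis-silyl ether | C/C1=C/CC/C(CO[Si](C)(C)C(C)(C)C)=C/[C@H]2OC(=O)C(=C)[C@H]2[C@@H](O[Si](C)(C)C(C)(C)C)C1
A3 | alternative 2 | 1-[(E)-2-methoxyvinyl]-6-(prop-1-en-2-yl)-3-[(tert-butyldimethylsilyloxy)methyl]cyclohex-2-en-1-ol (one diastereomer) | CO/C=C/[C@]1(O)C=C(CO[Si](C)(C)C(C)(C)C)CC[C@H]1C(C)=C
A4 | alternative 2 | 8-methoxy-15-(tert-butyldimethylsilyloxy)germacra-1(10)E,4(ring-cis)-dien-6-one | COC1C/C(C)=C/CC/C(CO[Si](C)(C)C(C)(C)C)=C\C(=O)C1
A5 | alternative 3 | seco-1,10 diene lactone (vinyl end at C2, isopropenyl end at C9, all four stereocentres in place) | C=CCC/C(CO[Si](C)(C)C(C)(C)C)=C/[C@H]1OC(=O)[C@@H](C)[C@H]1[C@@H](O[Si](C)(C)C(C)(C)C)CC(C)=C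
A6 | alternative 3 | 8,15-bis(tert-butyldimethylsilyloxy)germacra-1(10)Z,4Z-dien-12,6-olide with the target configuration | C/C1=C/CC/C(CO[Si](C)(C)C(C)(C)C)=C/[C@H]2OC(=O)[C@@H](C)[C@H]2[C@@H](O[Si](C)(C)C(C)(C)C)C1
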